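**Retrosynthetic overview**

- Target ⇒ open-chain (2Z,6Z,10E,12R)-tetraene hydroxy acetate. The oxirane is the only ring and is closed last, by catalyst-controlled oxygen transfer to the 6,7-alkene of the finished polyene, as in the presumed biogenesis.
- Tetraene alcohol ⇒ C12–C13 disconnection: reagent-controlled 2-isopropylallylboration of a C1–C12 (2Z,6Z,10E)-enal acetate (sets 12R).
- Enal ⇒ cross-metathesis of a C1–C10 triene acetate with methacrolein (sets 10E and the C12 carbonyl).
- Triene ⇒ C7–C8 Negishi disconnection to a (Z)-vinyl iodide and butenylzinc; vinyl iodide ⇒ iodo-Wittig on a C1–C6 aldehyde (sets 6Z).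
- C1–C6 aldehyde ⇒ ozonolysis of neryl acetate, which supplies the 2Z alkene and the acetate.

Assumption: carbons are numbered C1 (CH2OAc) to C16 along the main chain, and every organometallic or chiral reagent listed as a starting material is bought as the commercial solution or solid.

**Route**

Step 1
Reactants: 1 neryl acetate, (2Z)-3,7-dimethylocta-2,6-dien-1-yl acetate
Product: 3 (2Z)-3-methyl-6-oxohex-2-en-1-yl acetate, via secondary ozonide 2 (not isolated)
Conditions: O3 (1.0 equiv), CH2Cl2, −78 °C; then PPh3, −78 °C to rt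
Reagents that add atoms: ozone, [O-][O+]=O
Why: Criegee ozonolysis is electrophilic, so one equivalent of ozone cleaves the electron-rich isopropylidene alkene much faster than the 2,3-alkene deactivated by the allylic acetate, and reductive cleavage of the ozonide leaves the 2Z geometry untouched.

Step 2
Reactants: 3 (2Z)-3-methyl-6-oxohex-2-en-1-yl acetate; 4 ethyltriphenylphosphonium iodide
Product: 8 (2Z,6Z)-7-iodo-3-methylocta-2,6-dien-1-yl acetate, via ethylidenetriphenylphosphorane 5 (not isolated), via (1-iodoethyl)triphenylphosphonium iodide 6 (not isolated), via (1-iodoethylidene)triphenylphosphorane 7 (not isolated)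
Conditions: 4, n-BuLi, THF, 0 °C; I2, −78 °C; NaN(SiMe3)2, −78 to −20 °C; then 3, −78 °C to rt
Reagents that add atoms: ethyltriphenylphosphonium iodide (4), CC[P+](c1ccccc1)(c1ccccc1)c1ccccc1.[I-]; iodine, II
Why: Stork–Zhao-type Wittig olefination with the α-iodo ylide is kinetically controlled and places iodine cis to the chain (typically ≥10:1), which fixes the geometry of the future C6=C7 alkene, while the aldehyde reacts far faster than the acetate at −78 °C.

Step 3
Reactants: 8 (2Z,6Z)-7-iodo-3-methylocta-2,6-dien-1-yl acetate; 9 but-3-en-1-ylzinc bromide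
Product: 10 (2Z,6Z)-3,7-dimethylundeca-2,6,10-trien-1-yl acetate
Conditions: 9 (1.3 equiv, 0.5 M in THF), PdCl2(dppf) (3 mol%), THF, 0 °C to rt
Reagents that add atoms: but-3-en-1-ylzinc bromide (9), C=CCC[Zn]Br
Why: Negishi sp2–sp3 coupling goes with retention, so the butenyl group takes the place of iodine cis to C5 and gives the 6Z trisubstituted alkene, and the vinyl iodide adds to zerovalent palladium far faster than the trisubstituted allylic acetate ionizes.

Step 4
Reactants: 10 (2Z,6Z)-3,7-dimethylundeca-2,6,10-trien-1-yl acetate; 11 methacrolein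
Product: 12 (2Z,6Z,10E)-3,7,11-trimethyl-12-oxododeca-2,6,10-trien-1-yl acetate
Conditions: 11 (5 equiv), second-generation Grubbs catalyst RuCl2(=CHPh)(PCy3)(H2IMes) (5 mol%), CH2Cl2, 40 °C
Reagents that add atoms: methacrolein (11), CC(=C)C=O
Why: Olefin cross-metathesis engages the only monosubstituted alkene in preference to the two trisubstituted ones and gives the thermodynamically favoured (E)-2-methyl-2-enal, which sets 10E and the C12 carbonyl in one step.

Step 5
Reactants: 12 (2Z,6Z,10E)-3,7,11-trimethyl-12-oxododeca-2,6,10-trien-1-yl acetate; 13 2,3-dimethylbut-1-ene; 14 (+)-B-methoxydiisopinocampheylborane (isopinocampheyl groups from (−)-α-pinene)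
Product: 19 (2Z,6Z,10E,12R)-12-hydroxy-3,7,11,15-tetramethyl-14-methylidenehexadeca-2,6,10-trien-1-yl acetate, via 2-isopropylallylpotassium 15 (not isolated), via potassium methoxyborate complex 16 (not isolated), via B-(2-isopropylallyl)diisopinocampheylborane 17 (not isolated), via diisopinocampheylborinate ester 18 (not isolated)
Conditions: 13, n-BuLi, KOtBu, THF, −78 to −50 °C; 14, −78 °C; BF3·OEt2, −78 °C; then 12, −78 °C; pH 7 buffer, H2O2, MeOH, 0 °C
Reagents that add atoms: 2,3-dimethylbut-1-ene (13), CC(C)C(C)=C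
Why: Schlosser metalation of the allylic methyl group followed by Brown asymmetric allylboration through a chair Zimmerman–Traxler transition state gives 1,2-addition to the enal, and the isopinocampheyl groups from (−)-α-pinene direct attack to the Re face of the aldehyde to set 12R (≥90% ee expected by analogy with methallylboration), the acetate being inert to the allylborane at −78 °C.

Step 6
Reactants: 19 (2Z,6Z,10E,12R)-12-hydroxy-3,7,11,15-tetramethyl-14-methylidenehexadeca-2,6,10-trien-1-yl acetate
Product: 20 (2Z,6R,7S,10E,12R)-6,7-epoxy-12-hydroxy-3,7,11,15-tetramethyl-14-methylidenehexadeca-2,10-dien-1-yl acetate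
Conditions: D-fructose-derived Shi ketone (30 mol%), KHSO5 (as 2KHSO5·KHSO4·K2SO4, added slowly), K2CO3, Bu4NHSO4, MeCN–CH2(OMe)2, aq. Na2B4O7 buffer (pH 10.5), −10 to 0 °C, stopped at about 85% conversion
Reagents that add atoms: potassium peroxymonosulfate (KHSO5), [K+].[O-]S(=O)(=O)OO
Why: In this Shi asymmetric epoxidation the bulky electrophilic dioxirane should prefer the isolated 6,7-alkene over the two alkenes deactivated by allylic oxygen and the less nucleophilic 1,1-disubstituted alkene, and the spiro transition state of the D-fructose-derived ketone (olefinic H cis to the small methyl group) delivers oxygen to the face that gives the (6R,7S)-cis-epoxide independently of the remote C12 centre.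

**Compound list**

1 | neryl acetate, (2Z)-3,7-dimethylocta-2,6-dien-1-yl acetate | CC(C)=CCC/C(C)=C\COC(C)=O | starting material
2 | secondary ozonide, (2Z)-5-(5,5-dimethyl-1,2,4-trioxolan-3-yl)-3-methylpent-2-en-1-yl acetate (trioxolane carbon undefined) | CC(=O)OC/C=C(C)\CCC1OOC(C)(C)O1 | intermediate
3 | (2Z)-3-methyl-6-oxohex-2-en-1-yl acetate | O=CCC/C(C)=C\COC(C)=O | intermediate
4 | ethyltriphenylphosphonium iodide | CC[P+](c1ccccc1)(c1ccccc1)c1ccccc1.[I-] | starting material
5 | ethylidenetriphenylphosphorane | CC=P(c1ccccc1)(c1ccccc1)c1ccccc1 | intermediate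
6 | (1-iodoethyl)triphenylphosphonium iodide | CC(I)[P+](c1ccccc1)(c1ccccc1)c1ccccc1.[I-] | intermediate
7 | (1-iodoethylidene)triphenylphosphorane | CC(I)=P(c1ccccc1)(c1ccccc1)c1ccccc1 | intermediate
8 | (2Z,6Z)-7-iodo-3-methylocta-2,6-dien-1-yl acetate (iodine cis to C5) | CC(=O)OC/C=C(C)\CC/C=C(\I)C | intermediate
9 | but-3-en-1-ylzinc bromide | C=CCC[Zn]Br | starting material
10 | (2Z,6Z)-3,7-dimethylundeca-2,6,10-trien-1-yl acetate | CC(=O)OC/C=C(C)\CC/C=C(C)\CCC=C | intermediate
11 | methacrolein, 2-methylprop-2-enal | CC(=C)C=O | starting material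
12 | (2Z,6Z,10E)-3,7,11-trimethyl-12-oxododeca-2,6,10-trien-1-yl acetate | CC(=O)OC/C=C(C)\CC/C=C(C)\CC/C=C(C)/C=O | intermediate
13 | 2,3-dimethylbut-1-ene | CC(C)C(C)=C | starting material
14 | (+)-B-methoxydiisopinocampheylborane (isopinocampheyl groups from (−)-α-pinene) | COB([C@H]1C[C@H]2C[C@@H]([C@@H]1C)C2(C)C)[C@H]1C[C@H]2C[C@@H]([C@@H]1C)C2(C)C | starting material
15 | 2-isopropylallylpotassium, (3-methyl-2-methylidenebutyl)potassium | [K+].[CH2-]C(=C)C(C)C | intermediate
16 | potassium methoxy(3-methyl-2-methylidenebutyl)diisopinocampheylborate | [K+].CO[B-](CC(=C)C(C)C)([C@H]1C[C@H]2C[C@@H]([C@@H]1C)C2(C)C)[C@H]1C[C@H]2C[C@@H]([C@@H]1C)C2(C)C | intermediate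
17 | B-(2-isopropylallyl)diisopinocampheylborane | C=C(CB([C@H]1C[C@H]2C[C@@H]([C@@H]1C)C2(C)C)[C@H]1C[C@H]2C[C@@H]([C@@H]1C)C2(C)C)C(C)C | intermediate
18 | diisopinocampheylborinate ester of 19 (B on the C12 oxygen) | C=C(C[C@@H](OB([C@H]1C[C@H]2C[C@@H]([C@@H]1C)C2(C)C)[C@H]1C[C@H]2C[C@@H]([C@@H]1C)C2(C)C)/C(C)=C/CC/C(C)=C\CC/C(C)=C\COC(C)=O)C(C)C | intermediate
19 | (2Z,6Z,10E,12R)-12-hydroxy-3,7,11,15-tetramethyl-14-methylidenehexadeca-2,6,10-trien-1-yl acetate | C=C(C[C@@H](O)/C(C)=C/CC/C(C)=C\CC/C(C)=C\COC(C)=O)C(C)C | intermediate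
20 | (2Z,6R,7S,10E,12R)-6,7-epoxy-12-hydroxy-3,7,11,15-tetramethyl-14-methylidenehexadeca-2,10-dien-1-yl acetate (cis-epoxide, C5 and C8 on the same side) | C=C(C[C@@H](O)/C(C)=C/CC[C@]1(C)O[C@@H]1CC/C(C)=C\COC(C)=O)C(C)C | target

**Totals**

Total step count: 6. Longest linear sequence: 6 steps (from neryl acetate; all coupling partners are bought).

**Steps most likely to fail, with fallbacks**

Step 6. One of four alkenes has to be oxidized; the threats are the C10 alkene next to the free hydroxyl and double epoxidation. The fallback sets out from 10 and comes back at 20. The oxirane is made while only one nucleophilic alkene exists: triene 10 is epoxidized under the same Shi conditions (the vinyl group does not react) to (2Z)-5-[(2R,3S)-3-(but-3-en-1-yl)-3-methyloxiran-2-yl]-3-methylpent-2-en-1-yl acetate F1. Cross-metathesis of F1 with 11 as in step 4 gives the epoxy enal (2Z)-3-methyl-5-[(2R,3S)-3-methyl-3-[(3E)-4-methyl-5-oxopent-3-en-1-yl]oxiran-2-yl]pent-2-en-1-yl acetate F2. Allylboration of F2 with 17, with BF3·OEt2 kept just below one equivalent relative to 16 so that no free Lewis acid meets the epoxide, gives the diisopinocampheylborinate of the target F3, which buffered H2O2 converts to 20.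

Step 2. The iodo-ylide olefination is often low-yielding and can give some E isomer or non-iodinated alkene. The fallback sets out from 3 and comes back at 10, and sets the geometry by selective coupling instead. Aldehyde 3 is converted with CBrCl3/PPh3 into the gem-dichloroalkene (2Z)-7,7-dichloro-3-methylhepta-2,6-dien-1-yl acetate F4. The chloride trans to the chain is replaced selectively by methyl (MeZnCl, PdCl2(DPEphos)) to give (2Z,6Z)-7-chloro-3-methylocta-2,6-dien-1-yl acetate F5. Negishi coupling of F5 with 9 under Pd(P(t-Bu)3)2 goes with retention to 10.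

Step 4. The ruthenium carbene may also touch the trisubstituted alkenes or give homodimer. The fallback sets out from 8 and comes back at 12, and installs the C12 oxygen by allylic C–H oxidation instead. Vinyl iodide 8 is coupled (PdCl2(dppf)) with (4-methylpent-3-en-1-yl)zinc bromide F6, made from 5-bromo-2-methylpent-2-ene and Zn/LiCl, to give (2Z,6Z)-3,7,11-trimethyldodeca-2,6,10-trien-1-yl acetate F7. SeO2 (cat.)/t-BuOOH oxidizes the terminal E-methyl group to (2Z,6Z,10E)-12-hydroxy-3,7,11-trimethyldodeca-2,6,10-trien-1-yl acetate F8, and MnO2 gives 12.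

**Further compounds**

F1 | step 6 | (2Z)-5-[(2R,3S)-3-(but-3-en-1-yl)-3-methyloxiran-2-yl]-3-methylpent-2-en-1-yl acetate | C=CCC[C@]1(C)O[C@@H]1CC/C(C)=C\COC(C)=O
F2 | step 6 | (2Z)-3-methyl-5-[(2R,3S)-3-methyl-3-[(3E)-4-methyl-5-oxopent-3-en-1-yl]oxiran-2-yl]pent-2-en-1-yl acetate | O=C/C(C)=C/CC[C@]1(C)O[C@@H]1CC/C(C)=C\COC(C)=O
F3 | step 6 | diisopinocampheylborinate ester of 20 (B on the C12 oxygen) | C=C(C[C@@H](OB([C@H]1C[C@H]2C[C@@H]([C@@H]1C)C2(C)C)[C@H]1C[C@H]2C[C@@H]([C@@H]1C)C2(C)C)/C(C)=C/CC[C@]1(C)O[C@@H]1CC/C(C)=C\COC(C)=O)C(C)C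
F4 | step 2 | (2Z)-7,7-dichloro-3-methylhepta-2,6-dien-1-yl acetate | CC(=O)OC/C=C(C)\CCC=C(Cl)Cl
F5 | step 2 | (2Z,6Z)-7-chloro-3-methylocta-2,6-dien-1-yl acetate | CC(=O)OC/C=C(C)\CC/C=C(\Cl)C
F6 | step 4 | (4-methylpent-3-en-1-yl)zinc bromide | CC(C)=CCC[Zn]Br
F7 | step 4 | (2Z,6Z)-3,7,11-trimethyldodeca-2,6,10-trien-1-yl acetate | CC(=O)OC/C=C(C)\CC/C=C(C)\CCC=C(C)C
F8 | step 4 | (2Z,6Z,10E)-12-hydroxy-3,7,11-trimethyldodeca-2,6,10-trien-1-yl acetate | CC(=O)OC/C=C(C)\CC/C=C(C)\CC/C=C(C)/CO
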